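**Retrosynthetic overview**

1. Ring numbering: C1 ketone, C2 (N), C3, C4 (carbinol), C5, C6 (Cl). The route rests on the C5=C6(Cl)–C1(=O) chloroenone of the cyclohexa-2,5-dienone ring beside the quaternary C4: this is what dichlorocarbene leaves after inserting into a cyclic silyl enol ether.
2. Key disconnection: C1–C6 and C5–C6 are cut, giving chloroform (source of C6 and its chlorine) and an enantiopure 5,5-disubstituted 2-silyloxycyclopentadiene. Because C4 is quaternary, the ring-expanded product cannot lose HCl and aromatise.
3. Ring order: the only carbocycle is bought as a five-membered ring and enlarged to the six-membered ring in the key step; no ring is closed by cyclisation.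
4. The silyloxydiene comes from (S)-4-hydroxy-4-alkylcyclopent-2-enone, made by anti 1,2-addition of a C5 Grignard reagent to (R)-4-silyloxycyclopentenone; that stereocentre relays its chirality to C4 and is then oxidised to the ketone.
5. After the key step: α-iodination at C2, copper-catalysed amidation with (2E,4S,6R)-4,6,8-trimethylnona-2,7-dienamide (from meso-2,4-dimethylglutaric anhydride by reduction, lipase desymmetrisation and two Wittig reactions), desilylation, ester hydrolysis.

Key step: step 6

Assumption: Pseudomonas fluorescens lipase (Amano AK) acetylates meso-2,4-dimethylpentane-1,5-diol to the (2R,4S)-5-acetoxy alcohol; were the antipode formed, the free hydroxyl would be silylated and the acetate removed before the first oxidation, so that the two termini are elaborated in the opposite order.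

**Route**

Step 1
Reactants: 1 (4R)-4-(tert-butyldimethylsilyloxy)cyclopent-2-en-1-one; 2 (5-bromopentyloxy)(tert-butyl)dimethylsilane
Product: 4 (1S,4R)-4-(tert-butyldimethylsilyloxy)-1-[5-(tert-butyldimethylsilyloxy)pentyl]cyclopent-2-en-1-ol, via [5-(tert-butyldimethylsilyloxy)pentyl]magnesium bromide 3 (not isolated)
Conditions: 2, Mg, THF, rt; anhydrous CeCl3, THF, −78 °C; then 1, −78 °C; aq NH4Cl; chromatography
Reagents that add atoms: none
Why: Organocerium 1,2-addition of the Grignard-derived nucleophile to the enone carbonyl is non-basic, so the β-silyloxy ketone is neither enolised nor attacked in the 1,4-sense, and the nucleophile should approach the flat ring anti to the C4 silyloxy group, setting the quaternary carbinol as 1S (hydroxyl cis to the silyl ether); the minor diastereomer is removed by chromatography here because it would end as the enantiomer once C4 is oxidised.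

Step 2
Reactants: 4 (1S,4R)-4-(tert-butyldimethylsilyloxy)-1-[5-(tert-butyldimethylsilyloxy)pentyl]cyclopent-2-en-1-ol
Product: 5 (1S,4R)-1-(5-hydroxypentyl)cyclopent-2-ene-1,4-diol
Conditions: TBAF, THF, 0 °C → rt
Reagents that add atoms: none
Why: Fluoride-mediated desilylation removes the primary and the secondary tert-butyldimethylsilyl ether in one operation under non-acidic conditions that do not ionise the tertiary allylic alcohol.

Step 3
Reactants: 5 (1S,4R)-1-(5-hydroxypentyl)cyclopent-2-ene-1,4-diol
Product: 6 5-[(1S)-1-hydroxy-4-oxocyclopent-2-en-1-yl]pentanoic acid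
Conditions: TEMPO (cat.), PhI(OAc)2, MeCN/H2O, rt
Reagents that add atoms: water, O
Why: Oxoammonium oxidation (TEMPO/PhI(OAc)2) in aqueous acetonitrile takes the primary alcohol through the aldehyde hydrate to the acid and the secondary allylic alcohol to the enone while the tertiary alcohol cannot be oxidised, so the former silyloxy stereocentre disappears and the quaternary centre remains as the only one.

Step 4
Reactants: 6 5-[(1S)-1-hydroxy-4-oxocyclopent-2-en-1-yl]pentanoic acid
Product: 7 methyl 5-[(1S)-1-hydroxy-4-oxocyclopent-2-en-1-yl]pentanoate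
Conditions: TMSCHN2, toluene/MeOH, 0 °C; AcOH quench
Reagents that add atoms: trimethylsilyldiazomethane, C[Si](C)(C)C=[N+]=[N-]
Why: Esterification of the carboxylic acid with trimethylsilyldiazomethane in methanol is neutral and fast, which avoids base-induced retro-aldol opening of the β-hydroxy ketone that would racemise the quaternary centre.

Step 5
Reactants: 7 methyl 5-[(1S)-1-hydroxy-4-oxocyclopent-2-en-1-yl]pentanoate
Product: 8 methyl 5-[(1R)-1,3-bis(triethylsilyloxy)cyclopenta-2,4-dien-1-yl]pentanoate
Conditions: TESOTf, Et3N, CH2Cl2, −78 → 0 °C; filtration through Et3N-deactivated silica; used at once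
Reagents that add atoms: triethylsilyl trifluoromethanesulfonate, CC[Si](CC)(CC)OS(=O)(=O)C(F)(F)F
Why: The silyl triflate with triethylamine silylates the tertiary alcohol and effects soft enolisation of the enone (silyl enol ether formation), and because the carbinol carbon is quaternary the α′-CH2 is the only enolisable position, so a single cross-conjugated 2-silyloxydiene results that has no hydrogen on its sp3 ring carbon and therefore cannot isomerise by 1,5-hydrogen shift.

Step 6
Reactants: 8 methyl 5-[(1R)-1,3-bis(triethylsilyloxy)cyclopenta-2,4-dien-1-yl]pentanoate; 9 chloroform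
Product: 12 methyl 5-[(1R)-3-chloro-4-oxo-1-(triethylsilyloxy)cyclohexa-2,5-dien-1-yl]pentanoate, via dichlorocarbene 10 (not isolated), via dichlorocyclopropane adduct 11 (not isolated)
Conditions: CHCl3, KOtBu (added in portions), pentane, −40 → 0 °C; pH 7 buffer, then rt
Reagents that add atoms: none
Why: Dichlorocarbene 10, formed by α-elimination from chloroform and potassium tert-butoxide, adds cheletropically to the most electron-rich alkene of 8, the silyl enol ether C2=C3 of the diene, to give the 6,6-dichlorobicyclo[3.1.0]hexene 11; disrotatory electrocyclic opening with departure of the endo chloride then breaks the former enol ether C–C bond, and the silyloxy-stabilised allyl cation gives up its silyl group to chloride to reveal the ketone flanked by the new chloroalkene. The closest known reaction type is the dihalocarbene ring expansion of cyclic silyl enol ethers to 2-halocycloalk-2-enones, related to the cyclopentadiene-to-chlorobenzene expansion. The six-membered ring is not closed by cyclisation but arises by one-carbon enlargement of the five-membered ring, forming C1–C6 and C5–C6 (target numbering) with C6 and its chlorine supplied by chloroform. No stereocentre is created: both cyclopropane carbons end sp2, so attack on either face converges on one product, and the quaternary C4 is untouched, its former CH2 neighbour becoming the chlorinated enone arm and its former alkene neighbour the unsubstituted arm. The step needs site selectivity for the oxygen-bearing alkene over the other ring alkene, which the donor oxygen secures towards an electrophilic carbene, and it relies on C4 being quaternary so that the adduct cannot lose HCl and aromatise; adding the base last, in portions and cold, keeps the methyl ester and the silyl ethers intact.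

Step 7
Reactants: 12 methyl 5-[(1R)-3-chloro-4-oxo-1-(triethylsilyloxy)cyclohexa-2,5-dien-1-yl]pentanoate
Product: 13 methyl 5-[(1S)-3-chloro-5-iodo-4-oxo-1-(triethylsilyloxy)cyclohexa-2,5-dien-1-yl]pentanoate
Conditions: I2, pyridine, CH2Cl2, 0 °C → rt; aq Na2S2O3
Reagents that add atoms: iodine, II
Why: Pyridine-mediated α-iodination of an enone (conjugate addition of pyridine at C3, iodination of the dienolate at C2, E1cB loss of pyridine) can only be completed on the arm that still carries an α-hydrogen, so iodine enters at C2 and the chlorinated arm is left as it is; the descriptor becomes S only because iodine outranks chlorine, the geometry being unchanged.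

Step 8
Reactants: 14 meso-2,4-dimethylglutaric anhydride
Product: 15 meso-(2R,4S)-2,4-dimethylpentane-1,5-diol
Conditions: LiAlH4, THF, 0 °C → reflux; aq NaOH work-up
Reagents that add atoms: none
Why: LiAlH4 reduction of the cyclic anhydride to the 1,5-diol proceeds without epimerisation of the two α-methyl centres, so the syn (meso) relationship of the anhydride is kept.

Step 9
Reactants: 15 meso-(2R,4S)-2,4-dimethylpentane-1,5-diol
Product: 16 (2S,4R)-5-hydroxy-2,4-dimethylpentyl acetate
Conditions: lipase AK (Pseudomonas fluorescens), vinyl acetate, THF, rt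
Reagents that add atoms: vinyl acetate, C=COC(C)=O
Why: Lipase-catalysed irreversible transesterification with vinyl acetate distinguishes the enantiotopic hydroxymethyl groups of the meso diol (enzymatic desymmetrisation), which fixes the absolute configuration of both methyl-bearing centres at once, and any over-acetylation to the diacetate preferentially consumes the minor enantiomer.

Step 10
Reactants: 16 (2S,4R)-5-hydroxy-2,4-dimethylpentyl acetate
Product: 17 (2S,4R)-2,4-dimethyl-5-oxopentyl acetate
Conditions: Dess–Martin periodinane, NaHCO3, CH2Cl2, 0 °C → rt; used crude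
Reagents that add atoms: none
Why: Buffered Dess–Martin oxidation gives the α-branched aldehyde under non-epimerising conditions, and the aldehyde is used directly.

Step 11
Reactants: 17 (2S,4R)-2,4-dimethyl-5-oxopentyl acetate; 18 isopropyltriphenylphosphonium iodide
Product: 20 (2S,4R)-2,4,6-trimethylhept-5-en-1-yl acetate, via isopropylidenetriphenylphosphorane 19 (not isolated)
Conditions: 18, n-BuLi, THF, 0 °C; then 17, −78 → 0 °C
Reagents that add atoms: none
Why: Wittig olefination with the non-stabilised isopropylidene ylide is much faster at the aldehyde than at the primary acetate at low temperature, raises no E/Z question because the new alkene carbon carries two methyl groups, and is quick enough at −78 °C to outrun epimerisation of the α-centre.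

Step 12
Reactants: 20 (2S,4R)-2,4,6-trimethylhept-5-en-1-yl acetate
Product: 21 (2S,4R)-2,4,6-trimethylhept-5-en-1-ol
Conditions: K2CO3 (cat.), MeOH, rt
Reagents that add atoms: none
Why: Base-catalysed transesterification of the acetate with methanol frees the primary alcohol without touching the alkene or the stereocentres.

Step 13
Reactants: 21 (2S,4R)-2,4,6-trimethylhept-5-en-1-ol
Product: 22 (2S,4R)-2,4,6-trimethylhept-5-enal
Conditions: Dess–Martin periodinane, NaHCO3, CH2Cl2, 0 °C → rt; used crude
Reagents that add atoms: none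
Why: Buffered Dess–Martin oxidation again delivers the α-branched aldehyde without epimerisation and leaves the trisubstituted alkene alone.

Step 14
Reactants: 22 (2S,4R)-2,4,6-trimethylhept-5-enal; 23 (2-amino-2-oxoethyl)triphenylphosphonium chloride
Product: 25 (2E,4S,6R)-4,6,8-trimethylnona-2,7-dienamide, via carbamoylmethylenetriphenylphosphorane 24 (not isolated)
Conditions: 23, KOtBu (slight deficit), THF, 0 °C; then 22, 0 °C → rt
Reagents that add atoms: none
Why: The Wittig reaction of the amide-stabilised ylide, pre-formed with a slight deficit of base so that no free base meets the aldehyde, is E-selective and delivers the primary (E)-enamide directly without epimerising the adjacent methyl-bearing centre.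

Step 15
Reactants: 13 methyl 5-[(1S)-3-chloro-5-iodo-4-oxo-1-(triethylsilyloxy)cyclohexa-2,5-dien-1-yl]pentanoate; 25 (2E,4S,6R)-4,6,8-trimethylnona-2,7-dienamide
Product: 26 methyl 5-[(1R)-3-chloro-4-oxo-1-(triethylsilyloxy)-5-{[(2E,4S,6R)-4,6,8-trimethylnona-2,7-dienoyl]amino}cyclohexa-2,5-dien-1-yl]pentanoate
Conditions: CuI (cat.), N,N′-dimethylethylenediamine (cat.), Cs2CO3, THF, 60 °C
Reagents that add atoms: none
Why: Goldberg-type copper-catalysed amidation of a vinyl iodide with a primary amide (CuI/diamine) is established for α-iodoenones, and oxidative addition at C–I is much faster than at the vinylic C–Cl, so the amide nitrogen is attached at C2 with the alkene in place and the chloride retained; the descriptor returns to R because nitrogen ranks below chlorine.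

Step 16
Reactants: 26 methyl 5-[(1R)-3-chloro-4-oxo-1-(triethylsilyloxy)-5-{[(2E,4S,6R)-4,6,8-trimethylnona-2,7-dienoyl]amino}cyclohexa-2,5-dien-1-yl]pentanoate
Product: 27 methyl 5-[(1R)-3-chloro-1-hydroxy-4-oxo-5-{[(2E,4S,6R)-4,6,8-trimethylnona-2,7-dienoyl]amino}cyclohexa-2,5-dien-1-yl]pentanoate
Conditions: HF·pyridine, pyridine, THF, 0 °C → rt
Reagents that add atoms: none
Why: Buffered HF·pyridine cleaves the tertiary triethylsilyl ether (fluoride-driven Si–O cleavage) without acid strong enough to protonate the trisubstituted alkene or to trigger dienone–phenol rearrangement of the quinol.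

Step 17
Reactants: 27 methyl 5-[(1R)-3-chloro-1-hydroxy-4-oxo-5-{[(2E,4S,6R)-4,6,8-trimethylnona-2,7-dienoyl]amino}cyclohexa-2,5-dien-1-yl]pentanoate
Product: 28 5-[(1R)-3-chloro-1-hydroxy-4-oxo-5-{[(2E,4S,6R)-4,6,8-trimethylnona-2,7-dienoyl]amino}cyclohexa-2,5-dien-1-yl]pentanoic acid (CNP0128873.1)
Conditions: pig liver esterase, pH 7.2 phosphate buffer/acetone, 30 °C
Reagents that add atoms: water, O
Why: Pig liver esterase hydrolyses the unhindered terminal methyl ester at neutral pH (enzymatic ester hydrolysis), which avoids exposing the 4-hydroxycyclohexadienone and the enamide to hydroxide.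

**Compound list**

1 | (4R)-4-(tert-butyldimethylsilyloxy)cyclopent-2-en-1-one | O=C1C=C[C@H](O[Si](C)(C)C(C)(C)C)C1 | starting material
2 | (5-bromopentyloxy)(tert-butyl)dimethylsilane | BrCCCCCO[Si](C)(C)C(C)(C)C | starting material
3 | [5-(tert-butyldimethylsilyloxy)pentyl]magnesium bromide | CC(C)(C)[Si](C)(C)OCCCCC[Mg]Br | intermediate
4 | (1S,4R)-4-(tert-butyldimethylsilyloxy)-1-[5-(tert-butyldimethylsilyloxy)pentyl]cyclopent-2-en-1-ol | O[C@]1(CCCCCO[Si](C)(C)C(C)(C)C)C=C[C@H](O[Si](C)(C)C(C)(C)C)C1 | intermediate
5 | (1S,4R)-1-(5-hydroxypentyl)cyclopent-2-ene-1,4-diol | O[C@]1(CCCCCO)C=C[C@H](O)C1 | intermediate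
6 | 5-[(1S)-1-hydroxy-4-oxocyclopent-2-en-1-yl]pentanoic acid | O=C1C=C[C@](O)(CCCCC(=O)O)C1 | intermediate
7 | methyl 5-[(1S)-1-hydroxy-4-oxocyclopent-2-en-1-yl]pentanoate | O=C1C=C[C@](O)(CCCCC(=O)OC)C1 | intermediate
8 | methyl 5-[(1R)-1,3-bis(triethylsilyloxy)cyclopenta-2,4-dien-1-yl]pentanoate | C1=C[C@](O[Si](CC)(CC)CC)(CCCCC(=O)OC)C=C1O[Si](CC)(CC)CC | intermediate
9 | chloroform | ClC(Cl)Cl | starting material
10 | dichlorocarbene | Cl[C]Cl | intermediate
11 | methyl 5-[(4R)-6,6-dichloro-1,4-bis(triethylsilyloxy)bicyclo[3.1.0]hex-2-en-4-yl]pentanoate (both cyclopropane-face diastereomers; ring-fusion centres left open) | COC(=O)CCCC[C@@]1(O[Si](CC)(CC)CC)C=CC2(O[Si](CC)(CC)CC)C1C2(Cl)Cl | intermediate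
12 | methyl 5-[(1R)-3-chloro-4-oxo-1-(triethylsilyloxy)cyclohexa-2,5-dien-1-yl]pentanoate | O=C1C=C[C@](O[Si](CC)(CC)CC)(CCCCC(=O)OC)C=C1Cl | intermediate
13 | methyl 5-[(1S)-3-chloro-5-iodo-4-oxo-1-(triethylsilyloxy)cyclohexa-2,5-dien-1-yl]pentanoate | O=C1C(I)=C[C@](O[Si](CC)(CC)CC)(CCCCC(=O)OC)C=C1Cl | intermediate
14 | meso-2,4-dimethylglutaric anhydride | C[C@H]1C[C@@H](C)C(=O)OC1=O | starting material
15 | meso-(2R,4S)-2,4-dimethylpentane-1,5-diol | OC[C@H](C)C[C@H](C)CO | intermediate
16 | (2S,4R)-5-hydroxy-2,4-dimethylpentyl acetate | OC[C@H](C)C[C@H](C)COC(C)=O | intermediate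
17 | (2S,4R)-2,4-dimethyl-5-oxopentyl acetate | O=C[C@H](C)C[C@H](C)COC(C)=O | intermediate
18 | isopropyltriphenylphosphonium iodide | CC(C)[P+](c1ccccc1)(c1ccccc1)c1ccccc1.[I-] | starting material
19 | isopropylidenetriphenylphosphorane | CC(C)=P(c1ccccc1)(c1ccccc1)c1ccccc1 | intermediate
20 | (2S,4R)-2,4,6-trimethylhept-5-en-1-yl acetate | CC(C)=C[C@H](C)C[C@H](C)COC(C)=O | intermediate
21 | (2S,4R)-2,4,6-trimethylhept-5-en-1-ol | CC(C)=C[C@H](C)C[C@H](C)CO | intermediate
22 | (2S,4R)-2,4,6-trimethylhept-5-enal | CC(C)=C[C@H](C)C[C@H](C)C=O | intermediate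
23 | (2-amino-2-oxoethyl)triphenylphosphonium chloride | NC(=O)C[P+](c1ccccc1)(c1ccccc1)c1ccccc1.[Cl-] | starting material
24 | carbamoylmethylenetriphenylphosphorane | NC(=O)C=P(c1ccccc1)(c1ccccc1)c1ccccc1 | intermediate
25 | (2E,4S,6R)-4,6,8-trimethylnona-2,7-dienamide | CC(C)=C[C@H](C)C[C@H](C)/C=C/C(N)=O | intermediate
26 | methyl 5-[(1R)-3-chloro-4-oxo-1-(triethylsilyloxy)-5-{[(2E,4S,6R)-4,6,8-trimethylnona-2,7-dienoyl]amino}cyclohexa-2,5-dien-1-yl]pentanoate | CC(C)=C[C@H](C)C[C@H](C)/C=C/C(=O)NC1=C[C@](O[Si](CC)(CC)CC)(CCCCC(=O)OC)C=C(Cl)C1=O | intermediate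
27 | methyl 5-[(1R)-3-chloro-1-hydroxy-4-oxo-5-{[(2E,4S,6R)-4,6,8-trimethylnona-2,7-dienoyl]amino}cyclohexa-2,5-dien-1-yl]pentanoate | CC(C)=C[C@H](C)C[C@H](C)/C=C/C(=O)NC1=C[C@](O)(CCCCC(=O)OC)C=C(Cl)C1=O | intermediate
28 | 5-[(1R)-3-chloro-1-hydroxy-4-oxo-5-{[(2E,4S,6R)-4,6,8-trimethylnona-2,7-dienoyl]amino}cyclohexa-2,5-dien-1-yl]pentanoic acid | CC(C)=C[C@H](C)C[C@H](C)/C=C/C(=O)NC1=C[C@](O)(CCCCC(=O)O)C=C(Cl)C1=O | target

**Step count**

Total step count: 17.
Longest linear sequence: 10 steps (steps 1–7 and 15–17 from 1; the amide branch, steps 8–14 followed by 15–17, is equally long).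

**Steps most likely to fail**

Step 6 (key step). The carbene may add unselectively, or a second time to the remaining ring alkene, and the butoxide may strip the enol silyl group before cyclopropanation so that the diene is lost as the enone or its decomposition products. The fallback sets out from 7 and comes back at 13. It replaces the chlorine-delivering carbene by a stepwise methylene insertion with later chlorination, and puts the iodine in first so that the two enone arms of the enlarged ring stay distinguishable and C4 stays stereogenic. Compound 7 would be iodinated (I2, pyridine, CH2Cl2) to methyl 5-[(1S)-1-hydroxy-3-iodo-4-oxocyclopent-2-en-1-yl]pentanoate F1, then bis-silylated (TESOTf, Et3N) to methyl 5-[(1S)-4-iodo-1,3-bis(triethylsilyloxy)cyclopenta-2,4-dien-1-yl]pentanoate F2. Cyclopropanation of the enol ether alkene with Et2Zn/CH2I2 (Furukawa–Simmons–Smith) would give methyl 5-[(4S)-2-iodo-1,4-bis(triethylsilyloxy)bicyclo[3.1.0]hex-2-en-4-yl]pentanoate F3. Oxidative opening with FeCl3 in DMF (Ito–Saegusa ring enlargement) would give the β-chloro ketone methyl 5-[(1R)-6-chloro-3-iodo-4-oxo-1-(triethylsilyloxy)cyclohex-2-en-1-yl]pentanoate F4, which NaOAc in methanol would dehydrochlorinate to methyl 5-[(1S)-3-iodo-4-oxo-1-(triethylsilyloxy)cyclohexa-2,5-dien-1-yl]pentanoate F5. α-Chlorination of the remaining unsubstituted enone arm with PhICl2/pyridine would then give 13.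

Step 15. Coupling of the weakly nucleophilic unsaturated primary amide may be slow, so that iodide 13 degrades under carbonate base and heat or is reduced back to 12. The fallback sets out from 13 (with aldehyde 22 for the acyl part) and comes back at 26. The N–vinyl bond is made with a small carbamate and the side chain is attached by N-acylation instead. Compound 13 would be coupled with tert-butyl carbamate (CuI, N,N′-dimethylethylenediamine, K3PO4, toluene) to methyl 5-[(1R)-3-[(tert-butoxycarbonyl)amino]-5-chloro-4-oxo-1-(triethylsilyloxy)cyclohexa-2,5-dien-1-yl]pentanoate F6. The carbamate would be cleaved with TMSOTf/2,6-lutidine and then methanol, which keeps the silyl ether, to give methyl 5-[(1R)-3-amino-5-chloro-4-oxo-1-(triethylsilyloxy)cyclohexa-2,5-dien-1-yl]pentanoate F7. Separately, 22 would be taken by Horner–Wadsworth–Emmons reaction with diethylphosphonoacetic acid (two equivalents of base) to (2E,4S,6R)-4,6,8-trimethylnona-2,7-dienoic acid F8, and this with 1-chloro-N,N,2-trimethylprop-1-en-1-amine to (2E,4S,6R)-4,6,8-trimethylnona-2,7-dienoyl chloride F9. Acylation of F7 with F9 (pyridine, CH2Cl2, 0 °C) would give 26.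

Step 17. The lipophilic ester may not be turned over by the enzyme, or the free quinol may degrade during long incubation. The fallback sets out from 26 and comes back at 28. The order of the two deprotections is inverted and the ester is cleaved chemically while the tertiary alcohol is still masked. Me3SnOH in 1,2-dichloroethane at 70 °C would give 5-[(1R)-3-chloro-4-oxo-1-(triethylsilyloxy)-5-{[(2E,4S,6R)-4,6,8-trimethylnona-2,7-dienoyl]amino}cyclohexa-2,5-dien-1-yl]pentanoic acid F10, and HF·pyridine would then remove the silyl ether to give 28.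

**Further compounds**

F1 | step 6 | methyl 5-[(1S)-1-hydroxy-3-iodo-4-oxocyclopent-2-en-1-yl]pentanoate | O=C1C(I)=C[C@](O)(CCCCC(=O)OC)C1
F2 | step 6 | methyl 5-[(1S)-4-iodo-1,3-bis(triethylsilyloxy)cyclopenta-2,4-dien-1-yl]pentanoate | IC1=C[C@](O[Si](CC)(CC)CC)(CCCCC(=O)OC)C=C1O[Si](CC)(CC)CC
F3 | step 6 | methyl 5-[(4S)-2-iodo-1,4-bis(triethylsilyloxy)bicyclo[3.1.0]hex-2-en-4-yl]pentanoate (both ring-fusion diastereomers) | COC(=O)CCCC[C@@]1(O[Si](CC)(CC)CC)C=C(I)C2(O[Si](CC)(CC)CC)C1C2
F4 | step 6 | methyl 5-[(1R)-6-chloro-3-iodo-4-oxo-1-(triethylsilyloxy)cyclohex-2-en-1-yl]pentanoate (mixture at C6) | O=C1C(I)=C[C@](O[Si](CC)(CC)CC)(CCCCC(=O)OC)C(Cl)C1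
F5 | step 6 | methyl 5-[(1S)-3-iodo-4-oxo-1-(triethylsilyloxy)cyclohexa-2,5-dien-1-yl]pentanoate | O=C1C(I)=C[C@](O[Si](CC)(CC)CC)(CCCCC(=O)OC)C=C1
F6 | step 15 | methyl 5-[(1R)-3-[(tert-butoxycarbonyl)amino]-5-chloro-4-oxo-1-(triethylsilyloxy)cyclohexa-2,5-dien-1-yl]pentanoate | CC(C)(C)OC(=O)NC1=C[C@](O[Si](CC)(CC)CC)(CCCCC(=O)OC)C=C(Cl)C1=O
F7 | step 15 | methyl 5-[(1R)-3-amino-5-chloro-4-oxo-1-(triethylsilyloxy)cyclohexa-2,5-dien-1-yl]pentanoate | NC1=C[C@](O[Si](CC)(CC)CC)(CCCCC(=O)OC)C=C(Cl)C1=O
F8 | step 15 | (2E,4S,6R)-4,6,8-trimethylnona-2,7-dienoic acid | CC(C)=C[C@H](C)C[C@H](C)/C=C/C(=O)O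
F9 | step 15 | (2E,4S,6R)-4,6,8-trimethylnona-2,7-dienoyl chloride | CC(C)=C[C@H](C)C[C@H](C)/C=C/C(=O)Cl
F10 | step 17 | 5-[(1R)-3-chloro-4-oxo-1-(triethylsilyloxy)-5-{[(2E,4S,6R)-4,6,8-trimethylnona-2,7-dienoyl]amino}cyclohexa-2,5-dien-1-yl]pentanoic acid | CC(C)=C[C@H](C)C[C@H](C)/C=C/C(=O)NC1=C[C@](O[Si](CC)(CC)CC)(CCCCC(=O)O)C=C(Cl)C1=O
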